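The 2-aminopyrimidine ring of meridianin F is disconnected into three pieces: N1'–C2'(NH2)–N3' is guanidine, C4' (the carbon bonded to indole C3) is the formyl carbon of an indole-3-carbaldehyde, and C5'–C6' is ethyl vinyl ether. One acid-promoted three-component annulation forms N3'–C4', C4'–C5' and N1'–C6' and closes the six-membered ring as a 1,4-dihydropyrimidine; dehydrogenation and N-deprotection finish the synthesis. The precursor is 5,6-dibromoindole-3-carbaldehyde carrying an N-tosyl group, which cancels the vinylogous-amide deactivation of the formyl group and is kept intact by using guanidine as its hydrochloride under Lewis-acidic, non-basic conditions.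

Key step: step 3

Assumption: the target has no stereocentre, so no enantiocontrol is needed (the one sp3 centre made in step 3 is racemic and is erased in step 4); guanidine is used as its commercial hydrochloride and 5,6-dibromoindole is taken as purchasable.

Step 1
Reactants: 1 5,6-dibromo-1H-indole
Product: 3 5,6-dibromo-1H-indole-3-carbaldehyde, via iminium salt 2 (not isolated)
Conditions: POCl3 (1.2 equiv), DMF, 0 → 40 °C; then 2 M aq. NaOH, 90 °C
Reagents that add atoms: N,N-dimethylformamide, CN(C)C=O (formyl carbon); water, O (carbonyl oxygen, delivered in the hydrolysis)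
Why: Vilsmeier–Haack formylation, in which the chloroiminium ion from DMF/POCl3 attacks the most nucleophilic indole position C3 (the two bromines slow but do not redirect the substitution) and alkaline hydrolysis of iminium salt 2 releases the aldehyde.

Step 2
Reactants: 3 5,6-dibromo-1H-indole-3-carbaldehyde; 4 p-toluenesulfonyl chloride
Product: 5 5,6-dibromo-1-tosyl-1H-indole-3-carbaldehyde
Conditions: NaH (1.2 equiv), THF–DMF, 0 °C; then 4, 0 °C → rt
Reagents that add atoms: none
Why: N-sulfonylation of the sodium salt of an acidic 3-formylindole N–H, which takes the nitrogen lone pair out of conjugation with the formyl group and so restores ordinary aldehyde electrophilicity for step 3.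

Step 3
Reactants: 5 5,6-dibromo-1-tosyl-1H-indole-3-carbaldehyde; 6 guanidine hydrochloride; 7 ethyl vinyl ether
Product: 10 4-(5,6-dibromo-1-tosyl-1H-indol-3-yl)-1,4-dihydropyrimidin-2-amine (racemic), via N-amidinyl imine 8 (not isolated), via ethoxy aminal 9 (not isolated)
Conditions: 6 (1.5 equiv), Yb(OTf)3 (10 mol %), 4 Å MS, MeCN–DMF (4:1), 60 °C; then 7 (4 equiv, portionwise), 45 → 80 °C, sealed vessel; sat. aq. NaHCO3 work-up, free base used promptly
Reagents that add atoms: none
Why: Proposed new method: under Yb(III)/guanidinium acid the aldehyde of 5 condenses with guanidine to the N-amidinyl imine 8, whose conjugate acid is a 1,3-diazadiene electrophile of the N-acyliminium type, and the nucleophilic CH2 terminus of ethyl vinyl ether adds to its carbon (C4'–C5'). The oxocarbenium ion so formed is trapped by the distal guanidine nitrogen (N1'–C6') in a 6-exo-trig closure, the C=O+ bond lying outside the new ring, so that the sequence amounts to a stepwise inverse-electron-demand aza-[4+2] and gives the cyclic N,O-aminal 9. Warming lets 9 ionise to the cyclic amidinyl iminium ion and lose a C5' proton, expelling ethanol and leaving the ene-guanidine 10, which stays protected as its guanidinium salt until the bicarbonate work-up. The closest known reaction types are the Biginelli condensation with guanidine salts and lanthanide-triflate-catalysed Povarov/Mannich additions of enol ethers to iminium ions. The only new stereocentre, C4', is formed without control as the racemate, which is immaterial because it becomes sp2 in step 4. The step needs the Mannich addition to beat hydrolysis and cationic oligomerisation of the vinyl ether and needs the sulfonamide to survive: the N-sulfonyl group makes the iminium carbon strongly electrophilic, the imine is pre-formed over sieves before slow addition of 7, and the hydrochloride of guanidine keeps the medium free of the base that would strip the tosyl group.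

Step 4
Reactants: 10 4-(5,6-dibromo-1-tosyl-1H-indol-3-yl)-1,4-dihydropyrimidin-2-amine
Product: 11 4-(5,6-dibromo-1-tosyl-1H-indol-3-yl)pyrimidin-2-amine
Conditions: DDQ (1.1 equiv), 1,4-dioxane, rt; aq. NaHCO3 wash
Reagents that add atoms: none
Why: Quinone dehydrogenation (oxidative aromatisation) of a dihydropyrimidine, in which hydride abstraction from the C4'–H flanked by N3', the C5'=C6' enamine and the indole is followed by loss of the N1' proton, driven by formation of the aromatic pyrimidine, while the sulfonamide and aryl bromides are inert to DDQ.

Step 5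
Reactants: 11 4-(5,6-dibromo-1-tosyl-1H-indol-3-yl)pyrimidin-2-amine
Product: 12 meridianin F, 4-(5,6-dibromo-1H-indol-3-yl)pyrimidin-2-amine
Conditions: 2 M aq. NaOH (4 equiv), 1,4-dioxane, 80 °C
Reagents that add atoms: none
Why: Alkaline hydrolysis of an N-sulfonylindole (hydroxide attack at sulfur with the indolide as leaving group, made good by the electron-poor 3-pyrimidinyl substituent), run without alcohol so that no alkyl tosylate can N-alkylate the product, and leaving the aryl bromides and aminopyrimidine untouched.

Compound list
1 | 5,6-dibromo-1H-indole | Brc1cc2cc[nH]c2cc1Br | starting material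
2 | [(5,6-dibromo-1H-indol-3-yl)methylidene]dimethyliminium salt (drawn as chloride) | C[N+](C)=Cc1c[nH]c2cc(Br)c(Br)cc12.[Cl-] | intermediate (not isolated)
3 | 5,6-dibromo-1H-indole-3-carbaldehyde | O=Cc1c[nH]c2cc(Br)c(Br)cc12 | intermediate
4 | p-toluenesulfonyl chloride | Cc1ccc(S(=O)(=O)Cl)cc1 | starting material
5 | 5,6-dibromo-1-tosyl-1H-indole-3-carbaldehyde | O=Cc1cn(S(=O)(=O)c2ccc(C)cc2)c2cc(Br)c(Br)cc12 | intermediate
6 | guanidine hydrochloride | NC(N)=N.Cl | starting material
7 | ethyl vinyl ether | C=COCC | starting material
8 | (E)-1-[(5,6-dibromo-1-tosyl-1H-indol-3-yl)methylidene]guanidine (N-amidinyl imine, reacts as its conjugate acid) | NC(=N)/N=C/c1cn(S(=O)(=O)c2ccc(C)cc2)c2cc(Br)c(Br)cc12 | intermediate (not isolated)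
9 | 4-(5,6-dibromo-1-tosyl-1H-indol-3-yl)-6-ethoxy-1,4,5,6-tetrahydropyrimidin-2-amine (racemic, mixture of diastereomers) | CCOC1CC(c2cn(S(=O)(=O)c3ccc(C)cc3)c3cc(Br)c(Br)cc23)N=C(N)N1 | intermediate (not isolated)
10 | 4-(5,6-dibromo-1-tosyl-1H-indol-3-yl)-1,4-dihydropyrimidin-2-amine (racemic) | NC1=NC(c2cn(S(=O)(=O)c3ccc(C)cc3)c3cc(Br)c(Br)cc23)C=CN1 | intermediate
11 | 4-(5,6-dibromo-1-tosyl-1H-indol-3-yl)pyrimidin-2-amine | Nc1nccc(-c2cn(S(=O)(=O)c3ccc(C)cc3)c3cc(Br)c(Br)cc23)n1 | intermediate
12 | meridianin F, 4-(5,6-dibromo-1H-indol-3-yl)pyrimidin-2-amine (achiral) | Nc1nccc(-c2c[nH]c3cc(Br)c(Br)cc23)n1 | target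

Total step count: 5. Longest linear sequence: 5 steps (1 → 3 → 5 → 10 → 11 → 12).

Steps most likely to fail

Step 3 (Proposed new method). The guanidinium ion may be too weakly nucleophilic under acidic conditions to condense with the aldehyde, or the vinyl ether may be consumed by hydrolysis and cationic oligomerisation before Mannich addition occurs. The fallback uses known chemistry, sets out from aldehyde 5 and returns at target 12. Addition of ethynylmagnesium bromide (THF, 0 °C) should give racemic 1-(5,6-dibromo-1-tosyl-1H-indol-3-yl)prop-2-yn-1-ol F1. Oxidation with activated MnO2 (CH2Cl2, rt) should give the ynone 1-(5,6-dibromo-1-tosyl-1H-indol-3-yl)prop-2-yn-1-one F2. Cyclocondensation of F2 with guanidine hydrochloride 6 and K2CO3 in refluxing 2-methoxyethanol (conjugate addition followed by dehydrative ring closure, the standard alkynone–amidine pyrimidine synthesis) builds the aromatic pyrimidine directly, passing through 11 in the flask. The hot carbonate medium is expected to cleave the N-sulfonyl group as well, so the sequence rejoins at 12 and makes steps 4 and 5 unnecessary.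

Step 4. Hydride abstraction from the electron-poor N-sulfonyl substrate may be incomplete, or the ene-guanidine may add covalently to the quinone. The fallback sets out from 10 and returns at 12 by reversing the order of the last two operations. Aqueous NaOH in 1,4-dioxane first removes the sulfonyl group to give 4-(5,6-dibromo-1H-indol-3-yl)-1,4-dihydropyrimidin-2-amine F3, in which the free indole nitrogen now feeds electron density to C4'. Stirring the same alkaline solution under air or an O2 balloon should then bring about base-mediated autoxidative aromatisation, the pathway by which dihydropyrimidines from enone–guanidine condensations aromatise, giving 12 without a quinone oxidant.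

Step 1. Electrophilic substitution on the bromine-deactivated indole may be sluggish, with incomplete conversion or competing N-formylation. The fallback sets out from 1 and returns at 5, replacing electrophilic formylation by an organometallic one. Iodination through the indolyl anion (I2, KOH, DMF, rt) should give 5,6-dibromo-3-iodo-1H-indole F4. N-Tosylation (NaH, then 4, THF) should give 5,6-dibromo-3-iodo-1-tosyl-1H-indole F5. Iodine–magnesium exchange with i-PrMgCl·LiCl (THF, −40 °C; the C–I bond exchanges far faster than the aryl C–Br bonds) should give (5,6-dibromo-1-tosyl-1H-indol-3-yl)magnesium chloride F6, which is quenched with DMF and worked up with aqueous NH4Cl to give aldehyde 5.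

Further compounds
F1 | step 3 | 1-(5,6-dibromo-1-tosyl-1H-indol-3-yl)prop-2-yn-1-ol (racemic) | C#CC(O)c1cn(S(=O)(=O)c2ccc(C)cc2)c2cc(Br)c(Br)cc12
F2 | step 3 | 1-(5,6-dibromo-1-tosyl-1H-indol-3-yl)prop-2-yn-1-one | C#CC(=O)c1cn(S(=O)(=O)c2ccc(C)cc2)c2cc(Br)c(Br)cc12
F3 | step 4 | 4-(5,6-dibromo-1H-indol-3-yl)-1,4-dihydropyrimidin-2-amine (racemic) | NC1=NC(c2c[nH]c3cc(Br)c(Br)cc23)C=CN1
F4 | step 1 | 5,6-dibromo-3-iodo-1H-indole | Ic1c[nH]c2cc(Br)c(Br)cc12
F5 | step 1 | 5,6-dibromo-3-iodo-1-tosyl-1H-indole | Ic1cn(S(=O)(=O)c2ccc(C)cc2)c2cc(Br)c(Br)cc12
F6 | step 1 | (5,6-dibromo-1-tosyl-1H-indol-3-yl)magnesium chloride | Cl[Mg]c1cn(S(=O)(=O)c2ccc(C)cc2)c2cc(Br)c(Br)cc12
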